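Readings and results are simulated for an exercise; scatter was added.

Fold the charges, the time and the earlier runs into one number before you read off any percentage.

| flask | electrophile | nucleophile | solid base | remark | time |
|---|---|---|---|---|---|
| north | 0.30 M (fed, over 3.0 min) | 0.77 M | 0.90 M | run made earlier; the fed solution adds 0.25 times the starting volume |  |
| north-east | 0.30 M (fed, over 3.0 min) | 1.1 M | 0.90 M | run made earlier; the fed solution adds 0.25 times the starting volume |  |
| Sunday's | 0.30 M (fed, over 3.0 min) | 0.540 M | 0.900 M | the fed solution adds 0.25 times the starting volume | 12 min |
| Wednesday's | 0.30 M (fed, over 3.0 min) | 0.700 M | 0.900 M | the fed solution adds 0.25 times the starting volume | 12 min |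

| run | time / min | electrophile / % | target / % |
|---|---|---|---|
| north | 1.33 | 41 | 2 |
| north | 3.00 | 91 | 11 |
| north | 4.00 | 84 | 18 |
| north | 6.00 | 72 | 26 |
| north | 8.00 | 65 | 36 |
| north-east | 0.667 | 23 | 0 |
| north-east | 1.00 | 31 | 3 |
| north-east | 2.00 | 58 | 8 |
| north-east | 3.00 | 85 | 12 |
| north-east | 5.00 | 71 | 29 |
| north-east | 8.00 | 55 | 47 |

(standard deviation of a reading: 1.5 percentage points)

- amounts are per litre of the starting volume; all of the dose is in the solution fed
- solid base is a solid; its amount is given per volume of the solution
- at the start none of the solid base is in solution
- percentages count the whole charge, also what has not yet gone in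

- part of the electrophile that has reacted at the end, Sunday's
- part of the electrophile that has reacted at the end, Wednesday's
- what raising the concentration of nucleophile from its lowest to its highest value here does to the part of the electrophile that has reacted (changes below 5 percentage points count as none) (it falls / it rises / no change)

After the feed the electrophile fades while target rises by about as much, so I count one target per electrophile reacted. The nucleophile falls as this goes on, and as a rough step I let one mean c(nucleophile) stand for it over the whole run. The fraction left is then the exponential of minus a product of three factors. The first is a rate coefficient. The second is the mean c(nucleophile): the charge less half of the electrophile reacted, taking one nucleophile per electrophile, divided by the dilution of 1.25. The third is the mean stay: the dose goes in evenly, so it is the time less half the dosing time.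

The last readings give the coefficient. The north run leaves 65 % at 8.00 min, which yields 0.115 M⁻¹ min⁻¹. The north-east run leaves 55 % at 8.00 min, which yields 0.111 M⁻¹ min⁻¹. I take 0.113 M⁻¹ min⁻¹. As a test of one number, the north-east run at 5.00 min should then have 28.5 % reacted, and the reading shows 29.0 %.

For Wednesday's flask, my first round with nucleophile as charged gives 48.7 % reacted. I put that back into the mean c(nucleophile) and go round again, which gives 0.597 and so 45.0 % reacted. This exposure number, the coefficient times mean c(nucleophile) times mean stay (a Damköhler number), counts the reaction lifetimes an average electrophile has stood through. Sunday's flask goes the same way to 0.457 and 36.7 %. The gap of 8.3 percentage points exceeds the margin of 5 points, so I expect a rise.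

The forecast gives 38 % (33 % to 43 %) for Sunday's flask, 45 % (40 % to 50 %) for Wednesday's, and it rises, on the ground that “the rate scales nearly with nucleophile concentration”. It stands on the same readings as my reckoning, so their nearness checks nothing.

The flasks give 34.7 % on Sunday's and 42.8 % on Wednesday's; going from Sunday's nucleophile to Wednesday's, the part reacted changes by 8.1 points, so the answer is: it rises.

    electrophile + nucleophile → acid set free + target (k = 0.120 M⁻¹ min⁻¹)
    nucleophile + acid set free ⇌ protonated nucleophile, settled at all times (K = 17000 M⁻¹)
    acid set free + free base ⇌ salt of the base (K = 1900 M⁻¹, k = 1.10 M⁻¹ min⁻¹)
    solid base ⇌ free base, rate k4*(cs4 - [free base]) while solid is left; crystals form when [free base] > cs4 (solubility = 0.0940 M, k = 0.0240 min⁻¹)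
    target → over-reaction product (k = 0.00260 min⁻¹)

Read back, Wednesday's result means an exposure of 0.559 against my 0.597. The rise comes from the difference in nucleophile: with Sunday's charge, Wednesday's flask drops from 42.8 % to 34.7 %. The exposure number scales with mean c(nucleophile), so I carry it to Wednesday's flask with 1.2 M of nucleophile. There it becomes 1.05, which means 65.0 % reacted, and that flask gives 62.6 %.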